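**Plan**
- The handle is the cis pair of oxygens on two adjacent fully substituted carbons of ring B: the C8 acetoxy oxygen and the C9 ether oxygen of ring C (O–C9–C11–C12–C13), the latter already tied to C13. C9–O and C8–O are therefore cut together, back to a C8=C9 alkene carrying a C13 tertiary alcohol.
- Further cuts: the ring D enol ether (from a 15,16-lactone), C9–C11 (B-alkyl Suzuki–Miyaura coupling of a C9 enol triflate with a vinyl carbinol lactone), and C1–C10/C4–C5 (quinone Diels–Alder reaction, allylidenecyclopropane standing in for a gem-dimethyl diene).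
- Forward: rings A and B form together in the cycloaddition; C7 and C6 are oxygenated; the C11–C16 lactone is joined at C9; ring C closes in the oxidative cyclisation; ring D is then taken to the enol ether and C8, C6 and C7 are finished.
- Stereochemistry: C5/C10 from the catalyst-controlled cycloaddition; C7 from convex-face enolate hydroxylation; C13 from a Sharpless epoxidation; C8/C9 from suprafacial addition anti to the C7 silyloxy group.

Key step: step 16

Remark: the SMILES places H-5 on the same face as the C10 methyl (cis-fused rings A/B) and this diastereomer is the one made; labdane numbering is used throughout, β being the face of the C10 methyl.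

**Step 1**
Reactants: 1 cyclopropyltriphenylphosphonium bromide; 2 acrolein
Product: 4 allylidenecyclopropane, via cyclopropylidenetriphenylphosphorane 3 (not isolated)
Conditions: KOt-Bu, THF, 0 °C to rt; then 2, 0 °C to rt; distil
Reagents that add atoms: none
Why: Wittig olefination of the enal by the non-stabilised cyclopropylidene ylide should give the volatile diene, whose strained terminus makes it a reactive surrogate for a gem-dimethyl diene; no stereocentre arises.

**Step 2**
Reactants: 5 2,6-dimethyl-1,4-benzoquinone; 4 allylidenecyclopropane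
Product: 6 cis-enedione (C6 and C9 ketones; C7=C8 and C2=C3; methyls on C8 and C10; C4 spirocyclopropane; 5β-H and 10β-CH3)
Conditions: (R)-3,3-diphenyl-1-(o-tolyl)tetrahydropyrrolo[1,2-c][1,3,2]oxazaborole·HNTf2 (20 mol%), CH2Cl2, −78 °C
Reagents that add atoms: none
Why: Lewis-acid-catalysed Diels–Alder reaction in which the chiral boron cation binds the only quinone oxygen flanked by α-C–H bonds, so that the CH2 terminus of the diene bonds to the methyl-bearing β-carbon (C10) and the cyclopropylidene carbon to C5, the cyclic dienophile enforces the cis fusion, and the aryl group of the (R)-catalyst is expected, from the α-C–H···O binding model, to cover the face leading to the enantiomer.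

**Step 3**
Reactants: 6 cis-enedione
Product: 8 keto enol triflate (C9–OTf on C8=C9; C6 ketone; C7 methylene), via lithium C9 enolate 7 (not isolated)
Conditions: LiBH(s-Bu)3, THF, −78 °C; then N-(5-chloropyridin-2-yl)triflimide, −78 to 0 °C
Reagents that add atoms: N-(5-chloropyridin-2-yl)bis(trifluoromethanesulfonyl)imide, FC(F)(F)S(=O)(=O)N(c1ccc(Cl)cn1)S(=O)(=O)C(F)(F)F
Why: Conjugate reduction with enolate trapping: the hindered borohydride should add hydride to the unsubstituted C7 of the enedione, unmasking only the tetrasubstituted C9 enolate, which is O-triflated before it can equilibrate; C5 is not enolised at −78 °C.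

**Step 4**
Reactants: 8 keto enol triflate
Product: 10 7β-hydroxy ketone (7β-OH; C6 ketone; C9 enol triflate), via sodium C6 dienolate 9 (not isolated)
Conditions: NaN(SiMe3)2, THF, −78 °C; 2-(phenylsulfonyl)-3-phenyloxaziridine, −78 °C; AcOH quench
Reagents that add atoms: 2-(phenylsulfonyl)-3-phenyloxaziridine, O=S(=O)(c1ccccc1)N1OC1c1ccccc1
Why: Enolate hydroxylation with an N-sulfonyloxaziridine: kinetic deprotonation at the doubly activated C7 methylene gives the dienolate, which should be oxidised at C7 from the convex β face, away from ring A and its C4 spiro carbon, setting the 7β-hydroxyl.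

**Step 5**
Reactants: 10 7β-hydroxy ketone
Product: 11 7β-(tert-butyldimethylsilyloxy) ketone
Conditions: t-BuMe2SiOTf, 2,6-lutidine, CH2Cl2, −78 to 0 °C
Reagents that add atoms: tert-butyldimethylsilyl triflate, CC(C)(C)[Si](C)(C)OS(=O)(=O)C(F)(F)F
Why: Standard silylation of a hindered secondary alcohol with a silyl triflate and a non-nucleophilic base; the bulky group is placed on C7 because it steers steps 6 and 16.

**Step 6**
Reactants: 11 7β-silyloxy ketone
Product: 12 6β-alcohol (6β-OH cis to 7β-OTBS; C9 enol triflate)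
Conditions: NaBH4, MeOH–CH2Cl2, −40 to 0 °C
Reagents that add atoms: none
Why: Borohydride reduction of an α-silyloxy ketone: with the 7β-silyloxy group pseudoaxial (allylic strain against the C8 methyl) hydride should add anti to it (Felkin–Anh) from the α face, giving the 6β-alcohol, while the enol triflate is inert.

**Step 7**
Reactants: 13 4-(tert-butyldimethylsilyloxy)butanal
Product: 14 2-[2-(tert-butyldimethylsilyloxy)ethyl]acrylaldehyde
Conditions: aq. CH2O, pyrrolidine (10 mol%), propionic acid (10 mol%), i-PrOH, 45 °C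
Reagents that add atoms: formaldehyde, C=O
Why: Amine-catalysed Mannich condensation–elimination (α-methylenation of an aldehyde) installs the 1,1-disubstituted alkene whose CH2 becomes C12.

**Step 8**
Reactants: 14 α-methylene aldehyde
Product: 15 2-[2-(tert-butyldimethylsilyloxy)ethyl]prop-2-en-1-ol
Conditions: NaBH4, CeCl3·7H2O, MeOH, 0 °C
Reagents that add atoms: none
Why: Luche reduction gives clean 1,2-reduction of the enal to the 2-substituted allylic alcohol without touching the silyl ether.

**Step 9**
Reactants: 15 allylic alcohol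
Product: 16 (S)-[2-(2-(tert-butyldimethylsilyloxy)ethyl)oxiran-2-yl]methanol
Conditions: Ti(Oi-Pr)4 (10 mol%), L-(+)-diethyl tartrate (12 mol%), t-BuOOH, 4 Å molecular sieves, CH2Cl2, −20 °C
Reagents that add atoms: tert-butyl hydroperoxide, CC(C)(C)OO
Why: Sharpless asymmetric epoxidation of a 2-substituted allylic alcohol; L-(+)-tartrate delivers oxygen to the face that gives the (S)-epoxide, as with methallyl alcohol, and this fixes the future C13.

**Step 10**
Reactants: 16 (S)-epoxy alcohol
Product: 17 (R)-4-(tert-butyldimethylsilyloxy)-2-vinylbutane-1,2-diol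
Conditions: Me3S+ I−, n-BuLi, THF, −15 °C to rt
Reagents that add atoms: trimethylsulfonium iodide, C[S+](C)C.[I-]
Why: One-carbon homologation of an epoxide to an allylic alcohol: dimethylsulfonium methylide opens the epoxide at its CH2 terminus and a second equivalent induces elimination of dimethyl sulfide, leaving the C13–O bond and hence the configuration untouched.

**Step 11**
Reactants: 17 vinyl diol
Product: 18 (R)-2-vinylbutane-1,2,4-triol
Conditions: pyridinium p-toluenesulfonate (cat.), MeOH, rt
Reagents that add atoms: none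
Why: Mild acid-catalysed methanolysis removes the primary silyl ether without ionising the tertiary allylic alcohol.

**Step 12**
Reactants: 18 triol
Product: 20 (R)-4-hydroxy-4-vinyldihydrofuran-2(3H)-one, via hydroxy lactol 19 (not isolated)
Conditions: TEMPO (20 mol%), PhI(OAc)2, CH2Cl2, rt
Reagents that add atoms: none
Why: Nitroxyl-catalysed oxidative lactonisation of a 1,4-diol: the unhindered C15 alcohol should be oxidised in preference to the neopentyl C16 alcohol, the aldehyde closes to the five-membered lactol with the C16 hydroxyl, and this is oxidised on to the γ-lactone.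

**Step 13**
Reactants: 20 vinyl lactone; 12 enol triflate
Product: 22 coupled diol (C9–C11 bond; free 6β-OH and C13–OH; 7β-OTBS; ring A alkene and spirocyclopropane retained), via B-alkyl-9-borabicyclononane 21 (not isolated)
Conditions: 20, 9-BBN, THF, rt; then 12, PdCl2(dppf)·CH2Cl2 (10 mol%), AsPh3, aq. K3PO4, DMF, rt to 50 °C
Reagents that add atoms: none
Why: Anti-Markovnikov hydroboration puts boron on C11 and B-alkyl Suzuki–Miyaura coupling with the enol triflate forges C9–C11, a coupling precedented for 2,6,6-trisubstituted cyclohexenyl triflates; free hydroxyls and the lactone are tolerated and no stereocentre is touched.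

**Step 14**
Reactants: 22 coupled diol
Product: 24 gem-dimethyl diol (saturated ring A; C4 gem-dimethyl; C8=C9 retained), via ring A-saturated spirocyclopropane 23 (not isolated)
Conditions: H2 (3 atm), PtO2, AcOH, rt
Reagents that add atoms: none
Why: Heterogeneous hydrogenation saturates the disubstituted C2=C3 bond and then hydrogenolyses the spirocyclopropane at its unsubstituted CH2–CH2 bond to the C4 gem-dimethyl group, while the tetrasubstituted C8=C9 bond, flanked by C7 and quaternary C10, should be too hindered to reduce.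

**Step 15**
Reactants: 24 gem-dimethyl diol
Product: 25 cyclisation precursor (6β-OTES; 7β-OTBS; C8=C9; free C13 tertiary alcohol)
Conditions: Et3SiCl, imidazole, DMF, 0 °C to rt
Reagents that add atoms: chlorotriethylsilane, CC[Si](Cl)(CC)CC
Why: Chemoselective silylation: the secondary 6β-hydroxyl reacts with the silyl chloride whereas the tertiary C13 hydroxyl, needed free for step 16, does not.

**Step 16**
Reactants: 25 cyclisation precursor
Product: 28 spiro ether lactone with free 8α-hydroxyl (ring C closed; 9α-O; 13S), via C13 perrhenate ester 26 (not isolated), via C8 oxorhenium ester 27 (not isolated)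
Conditions: Re2O7, 2,6-lutidine, CH2Cl2, rt; aq. NaHCO3
Reagents that add atoms: dirhenium heptoxide, O=[Re](=O)(=O)O[Re](=O)(=O)=O
Why: Re2O7 esterifies the C13 tertiary alcohol to the perrhenate 26, whose O–Re=O unit adds across the tetrasubstituted C8=C9 bond in a concerted [3+2] manner, so that the C13 oxygen bonds to C9 and an oxo oxygen to C8 on the same face, and hydrolysis of the pentavalent rhenium ester 27 on work-up frees the C8 hydroxyl. The closest known reaction is the heptavalent-rhenium syn-oxidative cyclisation of bishomoallylic alcohols to 2-(1-hydroxyalkyl)tetrahydrofurans. Ring C (O–C9–C11–C12–C13) closes in the 5-exo mode with respect to the tethered oxygen and becomes spiro to rings B and D. C9 and C8 are set together: their cis relation follows from the suprafacial addition, and the face is chosen by the substrate, whose cis-6β,7β-bis(silyloxy) pattern should hold ring B in the half-chair with the bulky 7β-OTBS group pseudoaxial over the β face next to C8, the carbon that receives the rhenium-bound oxygen, so that addition occurs on the α face, anti to the allylic C7–O bond, while C13 is carried in unchanged. The step needs α-face selectivity and suppression of acid-triggered ionisation at C13 or C7; the first rests on the C7 substituent, the second on the lutidine buffer and on the electron-withdrawing lactone and C16 oxygen that flank C13.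

**Step 17**
Reactants: 28 spiro ether lactone
Product: 29 lactol (C15 hemiacetal; anomeric mixture)
Conditions: i-Bu2AlH, CH2Cl2, −78 °C; aq. KNaC4H4O6 (potassium sodium tartrate)
Reagents that add atoms: none
Why: Partial reduction of a γ-lactone to the lactol with a dialkylaluminium hydride at low temperature, the tertiary C8 hydroxyl being merely deprotonated; the anomeric centre is of no consequence.

**Step 18**
Reactants: 29 lactol
Product: 31 dihydrofuran 8α-alcohol (ring D enol ether C14=C15), via anomeric mesylate 30 (not isolated)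
Conditions: MsCl, Et3N, CH2Cl2, −20 to 40 °C
Reagents that add atoms: none
Why: Dehydration of a lactol through its anomeric sulfonate and amine-induced β-elimination toward C14, the usual lactol-to-cyclic-enol-ether conversion; the hindered tertiary C8 hydroxyl should not be sulfonylated.

**Step 19**
Reactants: 31 dihydrofuran 8α-alcohol
Product: 32 8α-acetate
Conditions: Ac2O, DMAP, Et3N, CH2Cl2, 40 °C
Reagents that add atoms: acetic anhydride, CC(=O)OC(C)=O
Why: DMAP-catalysed acylation of the tertiary 8α-hydroxyl under basic conditions that leave the acid-sensitive enol ether and both silyl ethers intact.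

**Step 20**
Reactants: 32 8α-acetate
Product: 33 6β-alcohol (7β-OTBS and 8α-OAc retained)
Conditions: HF·pyridine, pyridine, THF, 0 °C
Reagents that add atoms: none
Why: Selective desilylation: buffered fluoride cleaves the triethylsilyl ether far faster than the more hindered tert-butyldimethylsilyl ether, and the excess pyridine protects the enol ether.

**Step 21**
Reactants: 33 6β-alcohol
Product: 34 6-ketone (7β-OTBS)
Conditions: Dess–Martin periodinane, NaHCO3, CH2Cl2, 0 °C to rt
Reagents that add atoms: none
Why: Dess–Martin oxidation under buffered, non-enolising conditions should give the C6 ketone without epimerising C5 or C7.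

**Step 22**
Reactants: 34 6-ketone
Product: 35 target, 8α-acetoxy-7β-hydroxy-9α,13:15,16-diepoxy-5β-labd-14-en-6-one (13S)
Conditions: Bu4NF, AcOH (1:1), THF, 0 °C to rt
Reagents that add atoms: none
Why: Acetic acid-buffered fluoride removes the C7 silyl group without generating free alkoxide, so the cis ring fusion at C5, the tertiary acetate (no O8 to O7 acyl shift) and the acid-labile spiro enol ether should survive.

**Compound list**
1 | cyclopropyltriphenylphosphonium bromide | [Br-].C1CC1[P+](c1ccccc1)(c1ccccc1)c1ccccc1 | starting material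
2 | acrolein | C=CC=O | starting material
3 | cyclopropylidenetriphenylphosphorane | C1CC1=P(c1ccccc1)(c1ccccc1)c1ccccc1 | intermediate
4 | allylidenecyclopropane | C=CC=C1CC1 | intermediate
5 | 2,6-dimethyl-1,4-benzoquinone | CC1=CC(=O)C=C(C)C1=O | starting material
6 | cis-enedione (5β-H, 10β-CH3; C6/C9 ketones; C7=C8, C2=C3; C4 spirocyclopropane) | CC1=CC(=O)[C@@H]2C3(CC3)C=CC[C@]2(C)C1=O | intermediate
7 | lithium C9 enolate of the C7,C8-reduced enedione | CC=1CC(=O)[C@@H]2C3(CC3)C=CC[C@]2(C)C=1[O-].[Li+] | intermediate
8 | keto enol triflate (C9–OTf, C8=C9, C6 ketone) | CC=1CC(=O)[C@@H]2C3(CC3)C=CC[C@]2(C)C=1OS(=O)(=O)C(F)(F)F | intermediate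
9 | sodium C6 dienolate of 8 | CC=1C=C([O-])[C@@H]2C3(CC3)C=CC[C@]2(C)C=1OS(=O)(=O)C(F)(F)F.[Na+] | intermediate
10 | 7β-hydroxy ketone | CC=1[C@@H](O)C(=O)[C@@H]2C3(CC3)C=CC[C@]2(C)C=1OS(=O)(=O)C(F)(F)F | intermediate
11 | 7β-(tert-butyldimethylsilyloxy) ketone | CC=1[C@@H](O[Si](C)(C)C(C)(C)C)C(=O)[C@@H]2C3(CC3)C=CC[C@]2(C)C=1OS(=O)(=O)C(F)(F)F | intermediate
12 | 6β-alcohol, 7β-OTBS, C9 enol triflate | CC=1[C@@H](O[Si](C)(C)C(C)(C)C)[C@@H](O)[C@@H]2C3(CC3)C=CC[C@]2(C)C=1OS(=O)(=O)C(F)(F)F | intermediate
13 | 4-(tert-butyldimethylsilyloxy)butanal | O=CCCCO[Si](C)(C)C(C)(C)C | starting material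
14 | 2-[2-(tert-butyldimethylsilyloxy)ethyl]acrylaldehyde | C=C(C=O)CCO[Si](C)(C)C(C)(C)C | intermediate
15 | 2-[2-(tert-butyldimethylsilyloxy)ethyl]prop-2-en-1-ol | C=C(CO)CCO[Si](C)(C)C(C)(C)C | intermediate
16 | (S)-[2-(2-(tert-butyldimethylsilyloxy)ethyl)oxiran-2-yl]methanol | OC[C@@]1(CCO[Si](C)(C)C(C)(C)C)CO1 | intermediate
17 | (R)-4-(tert-butyldimethylsilyloxy)-2-vinylbutane-1,2-diol | C=C[C@@](O)(CO)CCO[Si](C)(C)C(C)(C)C | intermediate
18 | (R)-2-vinylbutane-1,2,4-triol | C=C[C@@](O)(CO)CCO | intermediate
19 | (4R)-4-vinyltetrahydrofuran-2,4-diol (lactol, anomeric mixture) | C=C[C@]1(O)CC(O)OC1 | intermediate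
20 | (R)-4-hydroxy-4-vinyldihydrofuran-2(3H)-one | C=C[C@]1(O)CC(=O)OC1 | intermediate
21 | B-alkyl-9-borabicyclo[3.3.1]nonane from 20 (boron on C11) | C1CCC2CCCC1B2CC[C@]1(O)CC(=O)OC1 | intermediate
22 | coupled diol (C8=C9, 6β-OH, 7β-OTBS, ring A alkene and spirocyclopropane, C13 hydroxy lactone) | CC=1[C@@H](O[Si](C)(C)C(C)(C)C)[C@@H](O)[C@@H]2C3(CC3)C=CC[C@]2(C)C=1CC[C@]1(O)CC(=O)OC1 | intermediate
23 | ring A-saturated spirocyclopropane | CC=1[C@@H](O[Si](C)(C)C(C)(C)C)[C@@H](O)[C@@H]2C3(CC3)CCC[C@]2(C)C=1CC[C@]1(O)CC(=O)OC1 | intermediate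
24 | gem-dimethyl diol (6β-OH, C13–OH) | CC=1[C@@H](O[Si](C)(C)C(C)(C)C)[C@@H](O)[C@@H]2C(C)(C)CCC[C@]2(C)C=1CC[C@]1(O)CC(=O)OC1 | intermediate
25 | cyclisation precursor (6β-OTES, 7β-OTBS, C8=C9, C13 tertiary alcohol) | CC=1[C@@H](O[Si](C)(C)C(C)(C)C)[C@@H](O[Si](CC)(CC)CC)[C@@H]2C(C)(C)CCC[C@]2(C)C=1CC[C@]1(O)CC(=O)OC1 | intermediate
26 | C13 perrhenate ester of 25 | CC=1[C@@H](O[Si](C)(C)C(C)(C)C)[C@@H](O[Si](CC)(CC)CC)[C@@H]2C(C)(C)CCC[C@]2(C)C=1CC[C@]1(O[Re](=O)(=O)=O)CC(=O)OC1 | intermediate
27 | C8 oxorhenium ester of the cyclised product | O=[Re](=O)O[C@]1(C)[C@@H](O[Si](C)(C)C(C)(C)C)[C@@H](O[Si](CC)(CC)CC)[C@@H]2C(C)(C)CCC[C@]2(C)[C@@]12CC[C@@]1(CC(=O)OC1)O2 | intermediate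
28 | spiro ether lactone with free 8α-OH (9α,13-epoxide; 13S) | O[C@]1(C)[C@@H](O[Si](C)(C)C(C)(C)C)[C@@H](O[Si](CC)(CC)CC)[C@@H]2C(C)(C)CCC[C@]2(C)[C@@]12CC[C@@]1(CC(=O)OC1)O2 | intermediate
29 | lactol (C15 hemiacetal, anomeric mixture) | O[C@]1(C)[C@@H](O[Si](C)(C)C(C)(C)C)[C@@H](O[Si](CC)(CC)CC)[C@@H]2C(C)(C)CCC[C@]2(C)[C@@]12CC[C@@]1(CC(O)OC1)O2 | intermediate
30 | anomeric mesylate of 29 | O[C@]1(C)[C@@H](O[Si](C)(C)C(C)(C)C)[C@@H](O[Si](CC)(CC)CC)[C@@H]2C(C)(C)CCC[C@]2(C)[C@@]12CC[C@@]1(CC(OS(C)(=O)=O)OC1)O2 | intermediate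
31 | dihydrofuran 8α-alcohol | O[C@]1(C)[C@@H](O[Si](C)(C)C(C)(C)C)[C@@H](O[Si](CC)(CC)CC)[C@@H]2C(C)(C)CCC[C@]2(C)[C@@]12CC[C@@]1(C=COC1)O2 | intermediate
32 | 8α-acetate (6β-OTES, 7β-OTBS) | CC(=O)O[C@]1(C)[C@@H](O[Si](C)(C)C(C)(C)C)[C@@H](O[Si](CC)(CC)CC)[C@@H]2C(C)(C)CCC[C@]2(C)[C@@]12CC[C@@]1(C=COC1)O2 | intermediate
33 | 6β-alcohol (7β-OTBS, 8α-OAc) | CC(=O)O[C@]1(C)[C@@H](O[Si](C)(C)C(C)(C)C)[C@@H](O)[C@@H]2C(C)(C)CCC[C@]2(C)[C@@]12CC[C@@]1(C=COC1)O2 | intermediate
34 | 6-ketone (7β-OTBS, 8α-OAc) | CC(=O)O[C@]1(C)[C@@H](O[Si](C)(C)C(C)(C)C)C(=O)[C@@H]2C(C)(C)CCC[C@]2(C)[C@@]12CC[C@@]1(C=COC1)O2 | intermediate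
35 | 8α-acetoxy-7β-hydroxy-9α,13:15,16-diepoxy-5β-labd-14-en-6-one (13S) | CC(=O)O[C@]1(C)[C@@H](O)C(=O)[C@@H]2C(C)(C)CCC[C@]2(C)[C@@]12CC[C@@]1(C=COC1)O2 | target

**Step count**
Total: 22 steps. Longest linear sequence: 16 steps (steps 1–6 and 13–22; the lactone branch, steps 7–12 and 13–22, is equally long).

**Steps most likely to fail**

Step 16. The perrhenate may add to the β face, since on the α face the pseudoaxial C1 methylene of the cis-fused ring A also crowds C9. Alternatively perrhenic acid may ionise or dehydrate the tertiary carbinol before the [3+2] addition takes place. The fallback sets out from 25 and forms the same two C–O bonds in separate known operations. Dehydration of the β-hydroxy lactone (MsCl, excess Et3N) gives the butenolide F1. Stoichiometric OsO4–pyridine then dihydroxylates C8=C9 anti to the C7 silyloxy group and, after reductive work-up, gives the 8α,9α-diol F2. Base (DBU, CH2Cl2) brings about 5-exo oxa-Michael addition of the 9α-hydroxyl to C13 of the butenolide, closing ring C and coming back to the route at 28. C13 is set under equilibrating conditions, so an epimer at C13 would have to be separated or recycled through retro-Michael equilibration.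

Step 2. The strongly acidic boron cation may oligomerise or ring-open the strained diene, or facial discrimination of the quinone may be incomplete. The fallback sets out from 5 and 4: BF3·OEt2 (20 mol%, CH2Cl2, −78 °C) binds the same quinone oxygen, so the regiochemistry should be kept, and gives the racemic adduct F3. The enantiomers are separated by preparative chromatography on a cellulose carbamate chiral stationary phase, which returns to the route at 6.

Step 19. Acyl transfer to the doubly neopentyl tertiary hydroxyl may stall under nucleophilic catalysis, and forcing it through the alkoxide invites silyl migration from O7. The fallback sets out from 28, where no enol ether is yet present, and changes the order of events. Lewis-acid-assisted acetylation (Ac2O, MgBr2·OEt2, i-Pr2NEt, CH2Cl2) gives the acetoxy lactone F4. Disiamylborane, which leaves esters alone, reduces only the lactone to the acetoxy lactol F5. Dehydration as in step 18 (MsCl, Et3N) comes back to the route at 32.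

**Further compounds**
F1 | step 16 | butenolide from dehydration of 25 (C13=C14) | CC=1[C@@H](O[Si](C)(C)C(C)(C)C)[C@@H](O[Si](CC)(CC)CC)[C@@H]2C(C)(C)CCC[C@]2(C)C=1CCC1=CC(=O)OC1
F2 | step 16 | 8α,9α-diol butenolide | O[C@]1(C)[C@@H](O[Si](C)(C)C(C)(C)C)[C@@H](O[Si](CC)(CC)CC)[C@@H]2C(C)(C)CCC[C@]2(C)[C@@]1(O)CCC1=CC(=O)OC1
F3 | step 2 | racemic cis-enedione (6 together with its enantiomer; enantiomer shown) | CC1=CC(=O)[C@H]2C3(CC3)C=CC[C@@]2(C)C1=O
F4 | step 19 | 8α-acetoxy spiro ether lactone | CC(=O)O[C@]1(C)[C@@H](O[Si](C)(C)C(C)(C)C)[C@@H](O[Si](CC)(CC)CC)[C@@H]2C(C)(C)CCC[C@]2(C)[C@@]12CC[C@@]1(CC(=O)OC1)O2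
F5 | step 19 | 8α-acetoxy lactol (anomeric mixture) | CC(=O)O[C@]1(C)[C@@H](O[Si](C)(C)C(C)(C)C)[C@@H](O[Si](CC)(CC)CC)[C@@H]2C(C)(C)CCC[C@]2(C)[C@@]12CC[C@@]1(CC(O)OC1)O2
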